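The readings were generated by integration for substances that don't exist; the scatter is artificial.

**The wish.** Monomer in chains at 1.5 h was what I wanted from these flasks, and they differ in initiator.

| setting | elm | alder | spring | midnight | summer | winter | dawn |
|---|---|---|---|---|---|---|---|
| free monomer | 2 M | 2 M | 2.0 M | 2.0 M | 2.0 M | 2.0 M | 2.0 M |
| transfer agent | 0.060 M | 0.060 M | 0.0600 M | 0.0600 M | 0.0600 M | 0.0600 M | 0.0600 M |
| initiator | 6.7 mM | 130 mM | 6.0 mM | 30 mM | 80 mM | 20 mM | 40 mM |
| remark | run made earlier | run made earlier |  |  |  |  |  |
| time |  |  | 1.5 h | 1.5 h | 1.5 h | 1.5 h | 1.5 h |

| run | time / min | monomer in chains / % |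
|---|---|---|
| elm | 12.0 | 0 |
| elm | 30.0 | 2.7 |
| elm | 60.0 | 6.7 |
| elm | 90.0 | 11.3 |
| alder | 8.00 | 4.2 |
| alder | 15.0 | 14.1 |
| alder | 40.0 | 50.3 |
| alder | 90.0 | 86.1 |

(scatter of a reading: 0.5 percentage points)



- the flasks put in order of amount of monomer in chains, in percent of the free monomer charged, best first, at 1.5 h (spring / midnight / summer / winter / dawn)
- the same order at 12 h (spring / midnight / summer / winter / dawn)
- the amount of monomer in chains, in percent of the free monomer charged of the flask you put first, at 1.5 h
- the amount of monomer in chains, in percent of the free monomer charged of the flask you put last, at 1.5 h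

**Bench rule.** The bench habit says rate goes with the square root of initiator. Elm and alder were both read at 90.0 min, so I put those readings on a first-order measure, the logarithm of one over the share of the charge not in chains: 0.120 for elm, 1.97 for alder. Initiator rose by a factor of 19.4, whose root is 4.40, but the measure rose by 16.4, so the rule stopped working across this span.

**Initiator exponent.** I took an exponent of zero, where the measure does not move with initiator, as the zero of the scale. The initiator exponent, the usual apparent order, read 0.944, with the scatter of the readings in it: the logarithm of the rise in the measure over the logarithm of the rise in initiator.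

**My reckoning.** Scaling from the nearest run with that exponent, I got 10.2 % for spring from elm and 71.3 % for summer from alder. A positive exponent puts the flasks in order of initiator. The readings end at 90.0 min, so keeping that order at 12 h was my judgement.

**The result.** The forecast gave summer > dawn > midnight > winter > spring at 1.5 h and summer > dawn > midnight > winter > spring at 12 h, with 72 % first and 10.1 % last, saying “More initiator should stay ahead”. The flasks gave summer > dawn > midnight > winter > spring at 1.5 h, with 72.8 % and 10.4 %, and summer > dawn > midnight > winter > spring at 12 h.

    living end + transfer agent → dead chain (kL = 0.00220 M⁻¹ s⁻¹)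
    2 free monomer → homo dimer (k = 3.50 × 10⁻⁶ M⁻¹ s⁻¹)
    free monomer + living end → monomer in chains + living end, rate k3*[living end]*[free monomer] (k = 0.00790 M⁻¹ s⁻¹)
    free monomer + initiator → living end + monomer in chains (k = 1.90 × 10⁻⁴ M⁻¹ s⁻¹)

**What stood.** In spring at 1.50 h, the half-life of initiator by its step was 0.61 h, shorter than the 1.5 h of a living end against transfer agent as charged, reckoned for summer. At 1.50 h living end stood at 0.00326 M in spring and 0.0376 M in summer, a factor of 11.5, against 11.5 from the exponent. Summer's amount would have moved by 5 points at 68.4 mM or 94.6 mM of initiator.

**A neighbour.** For a neighbour of spring charged with 0.0015 M of initiator, the exponent applied to elm gave 2.88 % at 1.5 h. The computed flask gave 2.72 %.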